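The earlier runs and the new flask were computed on assumed constants, and the scatter is random.

If only the end of a flask is asked, the question is how the substrate splits between target and side product, and two chemists read the autumn and noon runs differently on that.

common to all: substrate 45 mM; partner 67.5 mM (in portions, 2)

|  | free catalyst | remark | time |
|---|---|---|---|
| autumn | 57 µM | run made earlier; portions every 15 min |  |
| noon | 130 µM | run made earlier; portions every 15 min |  |
| theta | 99 µM | the portions of partner follow each other after 15 min, the first at the start | 8.0 h |
| delta | 200 µM | the portions of partner follow each other after 15 min, the first at the start | 8.0 h |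

| run | time / h | target / % | catalyst intermediate B / % | side product / % | substrate / % |
|---|---|---|---|---|---|
| autumn | 0.417 | 13 | 1 | 0 | 92 |
| autumn | 0.667 | 16 | 0 | 6 | 81 |
| autumn | 1.00 | 23 | 0 | 5 | 71 |
| autumn | 1.50 | 36 | 0 | 15 | 56 |
| autumn | 2.50 | 54 | 1 | 26 | 23 |
| autumn | 4.00 | 73 | 0 | 30 | 2 |
| autumn | 6.00 | 73 | 2 | 25 | 2 |
| noon | 0.417 | 23 | 0 | 1 | 74 |
| noon | 0.667 | 38 | 0 | 7 | 57 |
| noon | 1.00 | 57 | 1 | 9 | 35 |
| noon | 1.50 | 78 | 0 | 15 | 7 |
| noon | 2.50 | 85 | 1 | 13 | 0 |
| noon | 4.00 | 86 | 4 | 18 | 0 |
| noon | 6.00 | 88 | 2 | 15 | 0 |

(scatter of a reading: 2 percentage points)

- in percentages every species weighs as the substrate in it: one side product counts as two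
- the analysis behind the earlier runs scatters by 2 percentage points, standard deviation

- which of these there is most of at the end, counted by the substrate in it, theta (side product / target / substrate / catalyst intermediate B)
- which of these there is most of at the end, counted by the substrate in it, delta (side product / target / substrate / catalyst intermediate B)
- how much there is at the end of the one of these that leads, in percent of the substrate charged: theta
- how much there is at the end of the one of these that leads, in percent of the substrate charged: delta

They agree on one point. Autumn has the smallest catalyst charge and reads 2% substrate at 4.00 h, and the asked 8.0 h is longer, so both treat theta and delta as finished flasks.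

The first chemist draws a straight line through the last target readings against charged c(free catalyst), 73% in autumn and 88% in noon. Her line gives 81.6% for theta and 102% for delta, and she reads delta as target with no side product worth counting.

The second chemist holds that side product runs beside the catalysed step at a pace that ignores catalyst, so that side product over target falls as one over charged c(free catalyst). In her view, side product over target times charged c(free catalyst) stays constant: the last readings give 19.5 µM for autumn and 22.2 µM for noon, and their mean is 20.8 µM. This K is the crossover catalyst level, the charged c(free catalyst) at which, in her view, target and side product end equal, a selectivity factor in catalyst units. Her target is then charged c(free catalyst) over that charge plus K, in parts of the substrate charged: 82.6% for theta and 90.6% for delta.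

The forecast takes this side, from its own end values. It says side product “stops once substrate is gone”, names target as the leader in theta and target in delta, and gives 83% for theta and 91% for delta.

Theta ends with target 82.3% and side product 17.7%, delta with target 90.0% and side product 9.98%, so the crossover view stands. Inside its runs, between 57 µM and 130 µM, the straight line misses theta by 0.70 percentage points, and outside them it overshoots delta by 12 points.

    partner + free catalyst ⇌ catalyst intermediate A (K = 340 M⁻¹, k = 38.0 M⁻¹ s⁻¹)
    substrate + catalyst intermediate A → catalyst intermediate B (k = 190 M⁻¹ s⁻¹)
    catalyst intermediate B ⇌ catalyst intermediate C (K = 0.820, k = 0.170 s⁻¹)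
    catalyst intermediate C → free catalyst + target (k = 0.210 s⁻¹)
    substrate + target → side product (k = 0.00200 M⁻¹ s⁻¹)

In theta, half of the turnover of substrate with catalyst intermediate A is done by 0.986 h, sooner than the 2.1 h half-life of target in the step to side product, with substrate held at its charge. K over charged c(free catalyst) is 0.211 for theta and 0.104 for delta, and these flasks end with side product over target at 0.215 and 0.111.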